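Compound numbers 1–25 are fixed by the steps below and are used in every section.

## Analysis of the target

The target is a depsidone: two benzene rings joined by an ether oxygen (O5) and an aryl ester (O10–C11) in a seven-membered 11H-dibenzo[b,e][1,4]dioxepin-11-one. Ring A (C1–C4) carries a methyl group at C1, a phenol at C3 and a formyl group at C4. Ring B (C5a–C9a) is hexasubstituted with six different groups: O5 at C5a, the lactol carbon on C6, the lactone carbonyl on C7, a chelated phenol at C8, the CH2O–fumarate half-ester at C9 and O10 at C9a. The only stereocentre is the lactol carbon of the five-membered hydroxylactone fused at C6/C7, with R configuration. It has no stereochemical partner and equilibrates through the ring-opened formyl acid, so it can only be fixed at the end and in the solid. The sensitive groups are the aryl lactone (base), the ortho-hydroxybenzyl ester (loss of carboxylate to an ortho-quinone methide under base or heat), the E-configured unsaturated half-ester, and two aldehyde-level carbons. The difficulties are a diaryl ether and an aryl ester that are each flanked by two ortho substituents on both rings, the fixed order of six substituents on ring B, and the oxidation of one aryl methyl group while the other stays. The strategy rests on ring B: the oxygens at C8 and C5a are para, and the two carbons between them (C7, C6) sit at carboxyl and formyl level. The unit C8–C9–C9a–C5a with its oxygens is therefore a 2,4-dioxygenated 3-methylfuran whose ring oxygen becomes O5, and C7–C6 is a 4-oxobut-2-ynoate acetal.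

## Retrosynthetic reasoning

**25 to 24 to 23.** The lactol carbon is stereolabile, so no covalent asymmetric step can set it durably. The R configuration is assigned last, by crystallising one diastereomeric salt (24) of the racemic acid 23 with a chiral tertiary amine while the epimers interconvert in solution, and then releasing 25 in the cold. The free carboxylic acid of the fumarate half-ester is the salt-forming handle.

**23 to 22.** The lactol C–O bond, the ring A phenol and the terminal acid are opened to a tert-butyl ester plus diethyl acetal on ring B, a methoxymethyl ether on ring A and a tert-butyl fumarate. One acid treatment of 22 removes all four. The ring B carboxyl is carried as a tert-butyl ester and not as a simple alkyl ester, because saponification at this stage would open the depsidone lactone and cleave the benzylic fumarate.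

**22 to 19 and 20.** The benzylic C–O bond at the C9 carbon is cut, leading back through bromide 21 to the methyl compound 19 and the half-ester 20. The cut is made here because the C9 methyl is ortho to the free C8 phenol, which in turn is para to O5, so it can be activated through an ortho-quinone methide. The ring A methyl is meta to its oxygen and cannot. This distinguishes the two methyl groups without radical chemistry, which would not discriminate the acetal and aldehyde C–H bonds.

**19 to 18 to 17.** The ester bond O10–C11 is cut to give hydroxy acid 18; the seven-membered ring closes readily once the diaryl ether holds acid and phenol together. Both the C9a oxygen and the ring A carboxyl are masked as benzyl derivatives in 17, so one hydrogenolysis unveils both.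

**17 to 10 and 16.** The ether bond C4a–O5 is cut. Ring A is the electrophile: in 16 the fluoride is flanked by formyl and ester groups. Ring B is the nucleophile through the non-chelated hydroxyl of hydroquinone 10. The forward step must distinguish the two hydroxyls of 10; the one next to the ester is hydrogen-bonded and its anion is delocalised into the carbonyl.

**10 to 4 and 7.** The bonds C5a–C6 and C7–C8 (depsidone locants) are cut. This is the key disconnection: a (4+2) cycloaddition of silyloxyfuran 4 with ynoate 7 gives oxabicycle 8, which opens to 9 and is desilylated to 10. The ring construction places all six ring B substituents in order: benzyloxy for O10, methyl for the C9 carbon, and ester and acetal already differentiated for the lactol.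

**4 to 2 to 1, and 7 to 5.** Furan 4 comes from tetronic acid 1 by O-benzylation (2) and silylation of the dienolate 3. Ynoate 7 comes from alkyne 5 by acylation of acetylide 6. Both are short and conventional, so the risk sits in the cycloaddition.

**16 to 15 to 13 to 12 to 11.** On ring A the ester carbon replaces a bromine (carbonylation of 15), the formyl group enters between fluorine and the protected oxygen by directed metalation of 13 through aryllithium 14, and the bromine enters para to the hydroxyl of 11 (12).

## Alternatives that were turned down

**Alternative 1: late C–H lactonisation of a ring B methyl.**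
- Disconnection: the benzylic C–O bond of the five-membered lactone is cut, leading back to the ortho-methyl carboxylic acid A2.
- Forward key step: under hypoiodite-forming photochemical conditions the carboxyl radical of A2 abstracts a hydrogen from the ortho methyl group; oxidation of the benzylic radical and capture by the carboxylate close the phthalide A1.
- In its favour: the atoms that become the lactol ring are a plain methyl group and an acid during the whole assembly, so no acid-labile acetal has to be carried. On this point it is stronger than the chosen route, which carries an acetal from step 3. The hydrogen abstraction is also directed to the one methyl group beside the acid.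
- Against it: A1 is at methylene level, one oxidation step below the lactol. A second benzylic oxidation is then needed beside the fumarate-bearing CH2, the ring A methyl and the aldehyde. The radical conditions also threaten the aldehyde C–H and the fumarate double bond, and the phenol acetates must be removed at the end without opening the depsidone. The key step also does nothing to build hexasubstituted ring B.
- Comparison: the chosen route brings the formyl carbon in at its final oxidation level and uses its key step to build ring B with all substituents in place.

**Alternative 2: ring B as a quinone, acyloxylation then SNAr.**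
- Disconnection: both C–O bonds of the seven-membered ring are cut at once, giving quinone A4 and fluoro acid A5.
- Forward key step: under carbonate base the carboxylate of A5 adds to the only hydrogen-bearing carbon of A4, and the resulting hydroquinone phenoxide displaces fluoride to give A3, which has the same structure as 19.
- In its favour: it is more convergent and shorter than the chosen route by two operations at this stage, and it avoids benzyl groups and a hydrogenolysis beside an aryl aldehyde. On step economy it is the stronger plan.
- Against it: carboxylates are weak and reversible donors toward quinones. The basic medium also invites tautomerisation of the methylquinone to a quinone methide and redox scrambling. The aryl ester formed next to a free phenoxide can migrate, which would exchange ether and ester positions. A4 itself is a fully substituted, electron-poor quinone that still has to be made, most plausibly from a hydroquinone of the type of 10.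
- Comparison: the chosen route reaches the same compound (19) by SNAr, hydrogenolysis and lactonisation, each a closed-shell reaction with a predictable outcome. The positions of ether and ester oxygen are fixed by which oxygen carries the benzyl group.

**Alternative 3: Michael–Dieckmann construction of ring B on a ring A aryloxyacrylate.**
- Disconnection: the C6–C7 and C9–C9a bonds of ring B are cut, giving enol triflate A8 and keto ester A7.
- Forward key step: under hydride base the enolate of A7 replaces the triflate of A8 by addition–elimination; the ethyl ketone enolate then acylates on the acrylate ester, and enolisation gives the resorcylate A6.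
- In its favour: ring B grows directly on the ring A oxygen, so no hindered intermolecular diaryl ether formation is needed. On this point it is stronger than the chosen route. The C9a oxygen also arrives free, and A7 is a cheap building block.
- Against it: the substitution takes place at a tetrasubstituted, acetal-bearing vinylic carbon and needs the right alkene geometry for ring closure. The second bond requires the less acidic ketone enolate to attack a hindered ester while the ring A allyl ester competes. A6 also lacks the ring A formyl group, which could not pass through the enolate chemistry and would have to be introduced afterwards between two oxygen substituents on a molecule with three esters.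
- Comparison: the chosen route couples a complete ring A and fixes the ring B regiochemistry by the polarisation of diene and dienophile; the price is the crowded SNAr.

Key step: step 4

Remark: the lactol carbon equilibrates in solution by ring–chain tautomerism, so the R configuration is fixed in the solid state (steps 14 and 15) and the product is kept cold and away from base.
Remark: which lactol epimer crystallises as the quinidine or quinine salt cannot be predicted; a calibration run settles the choice of alkaloid.
Remark: 3-methyltetronic acid 1 and (E)-4-(tert-butoxy)-4-oxobut-2-enoic acid 20, the half-ester of fumaric acid, are taken as purchasable.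

## Route

Step 1
Reactants: 1 3-methyltetronic acid (4-hydroxy-3-methylfuran-2(5H)-one)
Product: 2 4-(benzyloxy)-3-methylfuran-2(5H)-one
Conditions: BnOH, PPh3, DIAD, THF, 0 °C → rt
Reagents that add atoms: benzyl alcohol, OCc1ccccc1
Why: Mitsunobu O-alkylation of the acidic vinylogous acid; under these conditions the ambident anion is alkylated on the enol oxygen, which avoids the C-benzylation that benzyl halides and base tend to give.

Step 2
Reactants: 2 4-(benzyloxy)-3-methylfuran-2(5H)-one
Product: 4 4-(benzyloxy)-3-methyl-2-(trimethylsilyloxy)furan, via lithium furanolate 3 (not isolated)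
Conditions: LiN(i-Pr)2, THF, −78 °C; Me3SiCl, −78 °C → rt; pentane, filtration under Ar, used crude
Reagents that add atoms: chlorotrimethylsilane, C[Si](C)(C)Cl
Why: γ-Deprotonation of the tetronate at C5 gives the aromatic furanolate 3, which the hard silyl chloride traps on oxygen (silyl dienol ether formation); C3 is blocked by the methyl group, so no α-proton competes.

Step 3
Reactants: 5 3,3-diethoxyprop-1-yne
Product: 7 tert-butyl 4,4-diethoxybut-2-ynoate, via lithium acetylide 6 (not isolated)
Conditions: n-BuLi, THF, −78 °C; Boc2O, −78 → 0 °C; AcOH
Reagents that add atoms: di-tert-butyl dicarbonate, CC(C)(C)OC(=O)OC(=O)OC(C)(C)C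
Why: Acylation of a lithium acetylide with a dicarbonate is a standard route to tert-butyl alkynoates; the acetal is inert to the base, and the tert-butyl ester is chosen so that the ring B carboxyl can be released by acid in step 13.

Step 4
Reactants: 4 4-(benzyloxy)-3-methyl-2-(trimethylsilyloxy)furan; 7 tert-butyl 4,4-diethoxybut-2-ynoate
Product: 10 tert-butyl 4-(benzyloxy)-6-(diethoxymethyl)-2,5-dihydroxy-3-methylbenzoate, via oxabicyclic cycloadduct 8 (not isolated), via monosilylated hydroquinone 9 (not isolated)
Conditions: toluene, 2,6-lutidine (cat.), 80 °C, sealed tube, Ar; then MeOH, KF (cat.), 0 °C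
Reagents that add atoms: none
Why: A normal-electron-demand, asynchronous (4+2) cycloaddition between the electron-rich diene 4 and the ynoate 7 forms the bonds from furan C5 to the alkyne β-carbon and from furan C2 to the alkyne α-carbon and closes the six-membered carbocycle intermolecularly as the 7-oxanorbornadiene 8. The closest known reaction type is the Diels–Alder reaction of 2-silyloxyfurans with acetylenic esters followed by opening of the oxygen bridge to para-hydroxyphenol derivatives. In 8 the bridgehead silyl ketal ionises (C–O cleavage pushed by the silyloxy group and the benzyloxy-substituted double bond), the other bridgehead loses its proton, and arene 9 results, in which the former furan oxygen is the hydroxyl para to the silyloxy group; methanolysis of the labile aryl silyl ether gives 10. The two bridgehead stereocentres of 8 are racemic and transient and are erased on aromatisation, so no stereocontrol is needed. The selectivity that matters is regiochemistry: furan C5 carries the largest HOMO coefficient because the 2-silyloxy group (through the diene) and the 4-benzyloxy group (directly) both push electron density to it, and it bonds to the β-carbon of the ynoate, the acetal-bearing terminus with the largest LUMO coefficient, which places the ester next to the silyloxy-derived hydroxyl. The medium is kept free of Lewis and protic acids (trace lutidine) so that the silyl dienol ether does not add to the acetal in a vinylogous Mukaiyama sense.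

Step 5
Reactants: 11 3-fluoro-5-methylphenol
Product: 12 4-bromo-3-fluoro-5-methylphenol
Conditions: NBS, MeCN, −10 → 0 °C
Reagents that add atoms: N-bromosuccinimide, O=C1CCC(=O)N1Br
Why: Electrophilic aromatic bromination; for 3,5-disubstituted phenols the position para to the hydroxyl (here between F and CH3) is the usual site of attack in acetonitrile.

Step 6
Reactants: 12 4-bromo-3-fluoro-5-methylphenol
Product: 13 2-bromo-1-fluoro-5-(methoxymethoxy)-3-methylbenzene
Conditions: NaH, MOMCl, THF, 0 °C → rt
Reagents that add atoms: chloromethyl methyl ether, COCCl
Why: Williamson-type O-alkylation of the sodium phenoxide; the methoxymethyl ether protects the phenol through the SNAr and serves as a directing group in step 7.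

Step 7
Reactants: 13 2-bromo-1-fluoro-5-(methoxymethoxy)-3-methylbenzene
Product: 15 3-bromo-2-fluoro-6-(methoxymethoxy)-4-methylbenzaldehyde, via aryllithium 14 (not isolated)
Conditions: LiN(i-Pr)2, THF, −78 °C; DMF, −78 °C; AcOH
Reagents that add atoms: N,N-dimethylformamide, CN(C)C=O
Why: Directed ortho-metalation: the hydrogen flanked by fluorine and the acetal oxygen is the most acidic, the amide base does not exchange the bromine, and at −78 °C the ortho-fluoro aryllithium 14 is formylated before it can lose LiF.

Step 8
Reactants: 15 3-bromo-2-fluoro-6-(methoxymethoxy)-4-methylbenzaldehyde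
Product: 16 benzyl 2-fluoro-3-formyl-4-(methoxymethoxy)-6-methylbenzoate
Conditions: Pd(OAc)2 (cat.), Xantphos (cat.), CO (1 atm), BnOH, Et3N, toluene, 90 °C
Reagents that add atoms: carbon monoxide, [C-]#[O+]; benzyl alcohol, OCc1ccccc1
Why: Palladium-catalysed alkoxycarbonylation: zerovalent palladium inserts into the C–Br bond, CO insertion gives an acyl complex of divalent palladium, and benzyl alcohol intercepts it; the weak amine base keeps the alkoxide concentration too low for substitution of the activated fluoride.

Step 9
Reactants: 10 tert-butyl 4-(benzyloxy)-6-(diethoxymethyl)-2,5-dihydroxy-3-methylbenzoate; 16 benzyl 2-fluoro-3-formyl-4-(methoxymethoxy)-6-methylbenzoate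
Product: 17 benzyl 2-[6-(benzyloxy)-3-(tert-butoxycarbonyl)-2-(diethoxymethyl)-4-hydroxy-5-methylphenoxy]-3-formyl-4-(methoxymethoxy)-6-methylbenzoate
Conditions: Cs2CO3, DMF (degassed), 60 °C, Ar
Reagents that add atoms: none
Why: Nucleophilic aromatic substitution: the fluoride of 16 is activated by an ortho formyl and an ortho ester group, and the non-chelated, more electron-rich phenoxide of 10 (the oxygen that came from the furan ring) is the better nucleophile. The hydroxyl next to the ester is held in a hydrogen bond and its anion is delocalised into the carbonyl, the same bias that allows selective 5-O-alkylation of 2,5-dihydroxybenzoates.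

Step 10
Reactants: 17 benzyl 2-[6-(benzyloxy)-3-(tert-butoxycarbonyl)-2-(diethoxymethyl)-4-hydroxy-5-methylphenoxy]-3-formyl-4-(methoxymethoxy)-6-methylbenzoate
Product: 18 2-[3-(tert-butoxycarbonyl)-2-(diethoxymethyl)-4,6-dihydroxy-5-methylphenoxy]-3-formyl-4-(methoxymethoxy)-6-methylbenzoic acid
Conditions: H2 (1 atm), 10% Pd/C, EtOAc, rt, stopped after two equivalents of H2
Reagents that add atoms: none
Why: Hydrogenolysis cleaves the benzyl ether and the benzyl ester in one operation; in neutral ethyl acetate at 1 atm the doubly ortho-substituted aldehyde, the acetal and the methoxymethyl ether should be left in place.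

Step 11
Reactants: 18 2-[3-(tert-butoxycarbonyl)-2-(diethoxymethyl)-4,6-dihydroxy-5-methylphenoxy]-3-formyl-4-(methoxymethoxy)-6-methylbenzoic acid
Product: 19 tert-butyl 6-(diethoxymethyl)-4-formyl-8-hydroxy-3-(methoxymethoxy)-1,9-dimethyl-11-oxo-11H-dibenzo[b,e][1,4]dioxepine-7-carboxylate
Conditions: DCC, DMAP (cat.), CH2Cl2 (high dilution), 0 °C → rt
Reagents that add atoms: none
Why: Carbodiimide-mediated (Steglich-type) lactonisation closes the seven-membered depsidone ring; only the hydroxyl ortho to the ether bridge can reach the activated acid, whereas the chelated hydroxyl is para to the bridge and cannot cyclise.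

Step 12
Reactants: 19 tert-butyl 6-(diethoxymethyl)-4-formyl-8-hydroxy-3-(methoxymethoxy)-1,9-dimethyl-11-oxo-11H-dibenzo[b,e][1,4]dioxepine-7-carboxylate; 20 (E)-4-(tert-butoxy)-4-oxobut-2-enoic acid
Product: 22 tert-butyl [7-(tert-butoxycarbonyl)-6-(diethoxymethyl)-4-formyl-8-hydroxy-3-(methoxymethoxy)-1-methyl-11-oxo-11H-dibenzo[b,e][1,4]dioxepin-9-yl]methyl (2E)-but-2-enedioate, via benzylic bromide 21 (not isolated)
Conditions: NBS, CH2Cl2 (dry), −20 → 0 °C, dark; then 20 (excess), i-Pr2NEt, CH2Cl2, −20 °C → rt
Reagents that add atoms: none
Why: Phenol-directed side-chain bromination of a ring-blocked ortho-cresol (ipso attack of electrophilic bromine, loss of HBr to the ortho-quinone methide, re-addition of HBr), the behaviour known for fully substituted para-oxygenated phenols of the chromanol type, gives the ortho-hydroxybenzyl bromide 21 without net acid. The carboxylate of 20 then substitutes 21 through the same quinone methide. The ring A methyl is meta to its oxygen and cannot react this way, and the excess of buffered 20 keeps the quinone methide from dimerising.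

Step 13
Reactants: 22 tert-butyl [7-(tert-butoxycarbonyl)-6-(diethoxymethyl)-4-formyl-8-hydroxy-3-(methoxymethoxy)-1-methyl-11-oxo-11H-dibenzo[b,e][1,4]dioxepin-9-yl]methyl (2E)-but-2-enedioate
Product: 23 racemic lactol acid (fumarate half-ester of the depsidone hydroxylactone; both configurations at the lactol carbon)
Conditions: CF3CO2H/CH2Cl2/H2O, 0 °C → rt
Reagents that add atoms: water, O
Why: Acidolysis removes both tert-butyl esters as isobutene and hydrolyses the diethyl acetal and the methoxymethyl ether; the resulting ortho-formyl benzoic acid closes spontaneously to the hydroxylactone (ring–chain tautomerism), unselectively at the new lactol carbon, so 23 is racemic.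

Step 14
Reactants: 23 racemic lactol acid
Product: 24 alkaloid salt (1:1) of the R-configured lactol acid
Conditions: quinidine or quinine (1.0 equiv, whichever delivers the R lactol), MeCN/EtOAc, 40 → 5 °C, seeded slurry, prolonged ageing
Reagents that add atoms: quinidine or quinine, COC1=CC2=C(C=CN=C2C=C1)C(C3CC4CCN3CC4C=C)O
Why: Crystallisation-induced diastereomer transformation: the two lactol epimers of the salt interconvert in solution through the open formyl carboxylate (mutarotation), and the less soluble diastereomeric salt crystallises and drains the equilibrium, so the configuration at the lactol carbon is set by the lattice of the alkaloid salt. The alkaloid is a tertiary base, so it cannot condense with the ring A aldehyde, and one equivalent is consumed by the carboxylic acid, leaving the phenols protonated.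

Step 15
Reactants: 24 alkaloid salt (1:1) of the R-configured lactol acid
Product: 25 target: R-configured lactol acid (fumarate half-ester of the depsidone hydroxylactone)
Conditions: 1 M aq. HCl/EtOAc, 0 °C; crystallisation from cold EtOAc/heptane
Reagents that add atoms: none
Why: Proton transfer from the mineral acid releases the free acid at 0 °C; in a cold, acidic medium ring opening of the lactol is slow, and prompt crystallisation should retain the R configuration.

## Compound list

1 | 3-methyltetronic acid (4-hydroxy-3-methylfuran-2(5H)-one) | CC1=C(O)COC1=O | starting material
2 | 4-(benzyloxy)-3-methylfuran-2(5H)-one | CC1=C(OCc2ccccc2)COC1=O | intermediate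
3 | lithium 4-(benzyloxy)-3-methylfuran-2-olate | [Li+].[O-]c1occ(OCc2ccccc2)c1C | intermediate
4 | 4-(benzyloxy)-3-methyl-2-(trimethylsilyloxy)furan | C[Si](C)(C)Oc1occ(OCc2ccccc2)c1C | intermediate
5 | 3,3-diethoxyprop-1-yne | C#CC(OCC)OCC | starting material
6 | (3,3-diethoxyprop-1-yn-1-yl)lithium | [Li]C#CC(OCC)OCC | intermediate
7 | tert-butyl 4,4-diethoxybut-2-ynoate | CCOC(OCC)C#CC(=O)OC(C)(C)C | intermediate
8 | tert-butyl 5-(benzyloxy)-3-(diethoxymethyl)-6-methyl-1-(trimethylsilyloxy)-7-oxabicyclo[2.2.1]hepta-2,5-diene-2-carboxylate (racemic) | C[Si](C)(C)OC12OC(C(C(OCC)OCC)=C1C(=O)OC(C)(C)C)C(OCc1ccccc1)=C2C | intermediate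
9 | tert-butyl 4-(benzyloxy)-6-(diethoxymethyl)-5-hydroxy-3-methyl-2-(trimethylsilyloxy)benzoate | CC(C)(C)OC(=O)c1c(O[Si](C)(C)C)c(C)c(OCc2ccccc2)c(O)c1C(OCC)OCC | intermediate
10 | tert-butyl 4-(benzyloxy)-6-(diethoxymethyl)-2,5-dihydroxy-3-methylbenzoate | CC(C)(C)OC(=O)c1c(O)c(C)c(OCc2ccccc2)c(O)c1C(OCC)OCC | intermediate
11 | 3-fluoro-5-methylphenol | Cc1cc(O)cc(F)c1 | starting material
12 | 4-bromo-3-fluoro-5-methylphenol | Cc1cc(O)cc(F)c1Br | intermediate
13 | 2-bromo-1-fluoro-5-(methoxymethoxy)-3-methylbenzene | Cc1cc(OCOC)cc(F)c1Br | intermediate
14 | [3-bromo-2-fluoro-6-(methoxymethoxy)-4-methylphenyl]lithium | [Li]c1c(OCOC)cc(C)c(Br)c1F | intermediate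
15 | 3-bromo-2-fluoro-6-(methoxymethoxy)-4-methylbenzaldehyde | Cc1cc(OCOC)c(C=O)c(F)c1Br | intermediate
16 | benzyl 2-fluoro-3-formyl-4-(methoxymethoxy)-6-methylbenzoate | Cc1cc(OCOC)c(C=O)c(F)c1C(=O)OCc1ccccc1 | intermediate
17 | benzyl 2-[6-(benzyloxy)-3-(tert-butoxycarbonyl)-2-(diethoxymethyl)-4-hydroxy-5-methylphenoxy]-3-formyl-4-(methoxymethoxy)-6-methylbenzoate | Cc1cc(OCOC)c(C=O)c(Oc2c(C(OCC)OCC)c(C(=O)OC(C)(C)C)c(O)c(C)c2OCc2ccccc2)c1C(=O)OCc1ccccc1 | intermediate
18 | 2-[3-(tert-butoxycarbonyl)-2-(diethoxymethyl)-4,6-dihydroxy-5-methylphenoxy]-3-formyl-4-(methoxymethoxy)-6-methylbenzoic acid | Cc1cc(OCOC)c(C=O)c(Oc2c(C(OCC)OCC)c(C(=O)OC(C)(C)C)c(O)c(C)c2O)c1C(=O)O | intermediate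
19 | tert-butyl 6-(diethoxymethyl)-4-formyl-8-hydroxy-3-(methoxymethoxy)-1,9-dimethyl-11-oxo-11H-dibenzo[b,e][1,4]dioxepine-7-carboxylate | Cc1cc(OCOC)c(C=O)c2c1C(=O)Oc1c(C)c(O)c(C(=O)OC(C)(C)C)c(C(OCC)OCC)c1O2 | intermediate
20 | (E)-4-(tert-butoxy)-4-oxobut-2-enoic acid (mono-tert-butyl fumarate) | OC(=O)/C=C/C(=O)OC(C)(C)C | starting material
21 | tert-butyl 9-(bromomethyl)-6-(diethoxymethyl)-4-formyl-8-hydroxy-3-(methoxymethoxy)-1-methyl-11-oxo-11H-dibenzo[b,e][1,4]dioxepine-7-carboxylate | Cc1cc(OCOC)c(C=O)c2c1C(=O)Oc1c(CBr)c(O)c(C(=O)OC(C)(C)C)c(C(OCC)OCC)c1O2 | intermediate
22 | tert-butyl [7-(tert-butoxycarbonyl)-6-(diethoxymethyl)-4-formyl-8-hydroxy-3-(methoxymethoxy)-1-methyl-11-oxo-11H-dibenzo[b,e][1,4]dioxepin-9-yl]methyl (2E)-but-2-enedioate | Cc1cc(OCOC)c(C=O)c2c1C(=O)Oc1c(COC(=O)/C=C/C(=O)OC(C)(C)C)c(O)c(C(=O)OC(C)(C)C)c(C(OCC)OCC)c1O2 | intermediate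
23 | racemic lactol acid: (2E)-4-oxo-4-(arylmethoxy)but-2-enoic acid in which the aryl group is the 9-position of 4-formyl-3,8-dihydroxy-1-methyl-11H-dibenzo[b,e][1,4]dioxepin-11-one carrying a five-membered hydroxylactone fused at C6/C7 (C7–C(=O)–O–CH(OH)–C6), lactol carbon unassigned | Cc1cc(O)c(C=O)c2c1C(=O)Oc1c(COC(=O)/C=C/C(=O)O)c(O)c3c(c1O2)C(O)OC3=O | intermediate
24 | alkaloid salt (1:1) of 25 (carboxylate of the fumarate half-ester, lactol carbon R; alkaloid configuration not encoded in the SMILES) | Cc1cc(O)c(C=O)c2c1C(=O)Oc1c(COC(=O)/C=C/C(=O)[O-])c(O)c3c(c1O2)[C@H](O)OC3=O.COC1=CC2=C(C=CN=C2C=C1)C(C3CC4CC[NH+]3CC4C=C)O | intermediate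
25 | target: the acid of 23 with R configuration at the lactol carbon | Cc1cc(O)c(C=O)c2c1C(=O)Oc1c(COC(=O)/C=C/C(=O)O)c(O)c3c(c1O2)[C@H](O)OC3=O | target

## Step count and least certain steps

Total step count: 15. Longest linear sequence: 11 steps (steps 5 to 15, from 11). The ring B branch from 1 runs through 10 steps and the alkyne branch from 5 through 9.

**Step 4 (key step).** The cycloaddition may stall: the alkyne terminus that must bond to furan C5 is hindered by the acetal and activated by one ester only, so protodesilylation of the diene or interception at the open-chain conjugate-addition stage could take over. Fallback: an anionic Michael–Dieckmann annulation of the Hauser–Kraus type. It sets out from 2, deprotonated to the lithium furanolate 3, and from 7. In THF at −78 → 0 °C, 3 adds through C5 to the ynoate; the allenolate attacks the lactone carbonyl, the bicyclic alkoxide collapses with cleavage of the oxygen bridge, and tautomerisation and an acetic acid quench return the route at 10. No new isolable compound arises.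

**Step 12.** The electron-poor, chelated phenol may resist attack by electrophilic bromine. Alternatively, ipso attack at the ether-bearing para carbon followed by capture of adventitious water would cleave the diaryl ether, and the quinone methide could dimerise if carboxylate capture is slow. Fallback: dehydrogenation instead of halogenation. It sets out from 19, which is heated with DDQ and excess 20 in dry dioxane; hydride abstraction from the methyl group conjugated to the phenol gives the same quinone methide, which 20 captures. The route is rejoined at 22 without a new compound.

**Step 14.** The salts of both alkaloids may crystallise as the S epimer or as a solid solution of both epimers, epimerisation in the slurry may be too slow, or the base may induce loss of fumarate through the quinone methide. Fallback: chromatographic resolution. It sets out from 23, which is separated on a polysaccharide chiral stationary phase with an acidic modifier at low temperature. This delivers 25 directly and comes back to the route there. The unwanted S-configured lactol acid F1 is re-equilibrated to 23 by brief warming in solution and recycled.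

**Step 9.** Arylation may occur at the chelated oxygen, the substitution may stall because both partners carry two ortho substituents, or the hydroquinone may be oxidised by air. Fallback: a silyl group that survives the ring opening differentiates the hydroxyls. It sets out from 2, which is deprotonated as in step 2 and silylated with tert-butyldimethylsilyl chloride to 4-(benzyloxy)-2-[(tert-butyldimethylsilyl)oxy]-3-methylfuran F2. Cycloaddition with 7 as in step 4, without the methanolysis, should give tert-butyl 4-(benzyloxy)-2-[(tert-butyldimethylsilyl)oxy]-6-(diethoxymethyl)-5-hydroxy-3-methylbenzoate F3, because aromatisation only needs loss of the bridgehead proton and leaves the silyl group on its oxygen. SNAr of F3 with 16 then gives the silyl-protected diaryl ether F4, and fluoride (set free in the same pot or added as Bu4NF/AcOH) removes the silyl group. The route is rejoined at 17.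

**Step 13.** The ortho-hydroxybenzyl ester may solvolyse in the acid through a benzylic cation or quinone methide, losing fumaric acid. Fallback: accept the loss and reinstall the ester under equilibrium control. It sets out from 22; acid treatment to completion gives the racemic 9-(hydroxymethyl) depsidone lactol F5. Heating F5 with a large excess of fumaric acid in dioxane passes through the quinone methide and returns the route at 23.

## Further compounds

F0 | step 4 | none | none
F0 | step 12 | none | none
F1 | step 14 | S-configured lactol acid (enantiomer of 25) | Cc1cc(O)c(C=O)c2c1C(=O)Oc1c(COC(=O)/C=C/C(=O)O)c(O)c3c(c1O2)[C@@H](O)OC3=O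
F2 | step 9 | 4-(benzyloxy)-2-[(tert-butyldimethylsilyl)oxy]-3-methylfuran | CC(C)(C)[Si](C)(C)Oc1occ(OCc2ccccc2)c1C
F3 | step 9 | tert-butyl 4-(benzyloxy)-2-[(tert-butyldimethylsilyl)oxy]-6-(diethoxymethyl)-5-hydroxy-3-methylbenzoate | CC(C)(C)OC(=O)c1c(O[Si](C)(C)C(C)(C)C)c(C)c(OCc2ccccc2)c(O)c1C(OCC)OCC
F4 | step 9 | benzyl 2-[6-(benzyloxy)-3-(tert-butoxycarbonyl)-4-[(tert-butyldimethylsilyl)oxy]-2-(diethoxymethyl)-5-methylphenoxy]-3-formyl-4-(methoxymethoxy)-6-methylbenzoate | Cc1cc(OCOC)c(C=O)c(Oc2c(C(OCC)OCC)c(C(=O)OC(C)(C)C)c(O[Si](C)(C)C(C)(C)C)c(C)c2OCc2ccccc2)c1C(=O)OCc1ccccc1
F5 | step 13 | racemic 9-(hydroxymethyl) depsidone lactol (4-formyl-3,8-dihydroxy-9-(hydroxymethyl)-1-methyl depsidone with the C6/C7-fused hydroxylactone) | Cc1cc(O)c(C=O)c2c1C(=O)Oc1c(CO)c(O)c3c(c1O2)C(O)OC3=O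
A1 | alternative 1 | depsidone phthalide (methylene stage of the lactol ring, both phenols acetylated, tert-butyl fumarate) | Cc1cc(OC(C)=O)c(C=O)c2c1C(=O)Oc1c(COC(=O)/C=C/C(=O)OC(C)(C)C)c(OC(C)=O)c3c(c1O2)COC3=O
A2 | alternative 1 | depsidone with ring B carboxylic acid and ortho methyl group (precursor of A1) | Cc1cc(OC(C)=O)c(C=O)c2c1C(=O)Oc1c(COC(=O)/C=C/C(=O)OC(C)(C)C)c(OC(C)=O)c(C(=O)O)c(C)c1O2
A3 | alternative 2 | protected depsidone with ring B methyl, tert-butyl ester and diethyl acetal (same structure as 19) | Cc1cc(OCOC)c(C=O)c2c1C(=O)Oc1c(C)c(O)c(C(=O)OC(C)(C)C)c(C(OCC)OCC)c1O2
A4 | alternative 2 | tert-butyl 2-(diethoxymethyl)-5-methyl-3,6-dioxocyclohexa-1,4-diene-1-carboxylate | CC1=CC(=O)C(C(OCC)OCC)=C(C(=O)OC(C)(C)C)C1=O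
A5 | alternative 2 | 2-fluoro-3-formyl-4-(methoxymethoxy)-6-methylbenzoic acid | Cc1cc(OCOC)c(C=O)c(F)c1C(=O)O
A6 | alternative 3 | allyl 2-[2-(dimethoxymethyl)-4,6-dihydroxy-3-(methoxycarbonyl)-5-methylphenoxy]-4-(methoxymethoxy)-6-methylbenzoate | Cc1cc(OCOC)cc(Oc2c(O)c(C)c(O)c(C(=O)OC)c2C(OC)OC)c1C(=O)OCC=C
A7 | alternative 3 | methyl 3-oxopentanoate | CCC(=O)CC(=O)OC
A8 | alternative 3 | allyl 2-{[4,4-dimethoxy-1-methoxy-1-oxo-3-(trifluoromethanesulfonyloxy)but-2-en-2-yl]oxy}-4-(methoxymethoxy)-6-methylbenzoate | Cc1cc(OCOC)cc(OC(C(=O)OC)=C(OS(=O)(=O)C(F)(F)F)C(OC)OC)c1C(=O)OCC=C
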